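The route rests on cutting C6–C11 of cyclohexane ring B together with O–C2 of oxepane ring A (squalene numbering). This leads back to an acyclic (3S,6S,7S)-diepoxide that ends in a C10=C11 silyl enol ether and already carries cyclohexene ring C. One silyl triflate triggered oxa/carbacyclisation closes ring A through a bridged epoxonium ion and then ring B, setting C6 and C11 and relaying C3 and C7. The step exploits the anti O7–C7–C6–C11 array of the trans A/B fusion and the oxygen on C10. The resulting C10 ketone accepts methyl equatorially to give the axial tertiary alcohol. The precursor is assembled from geranylacetone and 2-methylcyclohexane-1,3-dione by cross-metathesis.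

Key step: step 12

Remark on numbering:
- C2 is CMe2–O, C3 is CHOH, C6 is the angular C–Me, C7 is CH–O, C10 is C(OH)Me and C11 is CH.
- C12–C13 is the linker and C14=C15 is the ring C alkene.
- C18 is CHOH, C19 is the quaternary carbon, C20–C21 is the side chain, C22 is CHOOH and C23 is the isopropenyl carbon.
- Ring A is the oxepane, ring B the cyclohexane and ring C the cyclohexene.
- The target is 3S,6S,7S,10R,11S,18R,19S,22S. The C10 hydroxyl is axial and cis to the C6 methyl, and the C18 hydroxyl is cis to the C20 chain.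

Remark on the chemistry: the L-fructose-derived epoxidation ketone and the oxazoline–sulfonamide ligand are taken as purchasable catalysts. The ligand antipode used is the one whose chromium alkenyl attacks the Si face of the aldehyde.

Step 1
Reactants: 1 2-methylcyclohexane-1,3-dione; 2 acrolein
Product: 3 3-(1-methyl-2,6-dioxocyclohexyl)propanal
Conditions: H2O, rt
Reagents that add atoms: none
Why: Michael addition of the soft C2 carbon acid of the 1,3-dione to acrolein builds the still prochiral quaternary C19 and brings in C20–C22.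

Step 2
Reactants: 3 3-(1-methyl-2,6-dioxocyclohexyl)propanal; 4 2-bromopropene
Product: 5 2-methyl-2-[(3R)-4-methyl-3-(triethylsilyloxy)pent-4-en-1-yl]cyclohexane-1,3-dione (22R)
Conditions: CrCl2 (10 mol %), chiral N-[2-(4-isopropyl-4,5-dihydrooxazol-2-yl)-6-methylphenyl]methanesulfonamide (12 mol %), Et3N (20 mol %), NiCl2 (2 mol %), Mn powder, TESCl, MeCN, rt
Reagents that add atoms: chlorotriethylsilane CC[Si](Cl)(CC)CC
Why: In this catalytic asymmetric Nozaki–Hiyama–Kishi alkenylation, zerovalent nickel activates the C–Br bond and the alkenyl group passes to ligand-bound trivalent chromium, which adds only to the aldehyde and on its Si face to set 22R, while TESCl releases the chromium alkoxide as the silyl ether and Mn returns divalent chromium.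

Step 3
Reactants: 5 the 22R TES ether dione
Product: 6 (2R,3R)-3-hydroxy-2-methyl-2-[(3R)-4-methyl-3-(triethylsilyloxy)pent-4-en-1-yl]cyclohexan-1-one (18R,19R,22R)
Conditions: (S)-2-methyl-CBS-oxazaborolidine (20 mol %), catecholborane (1.1 equiv), toluene, −60 °C; MeOH, aq. NaHCO3
Reagents that add atoms: none
Why: This Corey–Bakshi–Shibata reduction acts as a desymmetrisation, because the catalyst reads quaternary C19 as the large group and should deliver the 18R carbinol, and hydride approach anti to the longer C19 substituent selects the carbonyl so that the OH ends cis to the side chain, which fixes C19.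

Step 4
Reactants: 6 the hydroxy ketone
Product: 7 18-O-TBS ether of 6
Conditions: TBSOTf, 2,6-lutidine, CH2Cl2, −78 → 0 °C
Reagents that add atoms: tert-butyldimethylsilyl triflate CC(C)(C)[Si](C)(C)OS(=O)(=O)C(F)(F)F
Why: Silyl triflate silylation of the hindered neopentyl-type alcohol shuts off retro-aldol cleavage and leaves all stereocenters untouched.

Step 5
Reactants: 7 the silyloxy ketone
Product: 8 C15-methyl ketone (epimers at C15)
Conditions: LiN(iPr)2 (LDA), THF, −78 °C; MeI, −78 → −20 °C
Reagents that add atoms: iodomethane CI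
Why: This is a kinetic enolate alkylation in which C19 is quaternary, so only C15 can be deprotonated, and the C15 epimers are irrelevant because this carbon becomes sp2 in step 6.

Step 6
Reactants: 8 the C15-methyl ketone
Product: 9 C14 enol triflate carrying the tetrasubstituted C14=C15 alkene (18R,19R,22R)
Conditions: KN(SiMe3)2, THF, −78 → 0 °C; PhNTf2, −78 °C → rt
Reagents that add atoms: N-phenylbis(trifluoromethanesulfonimide) O=S(=O)(N(c1ccccc1)S(=O)(=O)C(F)(F)F)C(F)(F)F
Why: O-sulfonylation of the only enolate the ketone can form gives the tetrasubstituted enol triflate, as is known for 2,2,6-trisubstituted cyclohexanones.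

Step 7
Reactants: 9 the enol triflate
Product: 10 C14-allyl ring C diene (fragment R; 18R,19S,22R)
Conditions: allylSnBu3, Pd(PPh3)4 (5 mol %), LiCl, THF, reflux
Reagents that add atoms: allyltributylstannane C=CC[Sn](CCCC)(CCCC)CCCC
Why: Stille coupling of the hindered alkenyl triflate, with chloride-assisted transmetalation at divalent palladium, installs C13 and C12, while the allylic silyl ether is not ionised by zerovalent palladium.

Step 8
Reactants: 11 (E)-geranylacetone
Product: 12 (5S,6S,9S)-5,6:9,10-diepoxy-6,10-dimethylundecan-2-one (3S,6S,7S)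
Conditions: 1,2:4,5-di-O-isopropylidene-β-L-erythro-2,3-hexodiulo-2,6-pyranose (30 mol %), KHSO5 (as Oxone, 2KHSO5·KHSO4·K2SO4), K2CO3, Bu4NHSO4 (cat.), MeCN–dimethoxymethane/aq. Na2B4O7–Na2(EDTA) buffer, 0 °C
Reagents that add atoms: potassium peroxymonosulfate OOS(=O)(=O)[O-].[K+]
Why: In this Shi asymmetric epoxidation the chiral dioxirane meets each trisubstituted alkene in a spiro transition state, and the L-series ketone should give the S,S epoxide from the E alkene and the S epoxide from the prenyl end, which sets C3, C6 and C7.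

Step 9
Reactants: 12 the diepoxy methyl ketone
Product: 15 (6S,7S,10S)-6,7:10,11-diepoxy-7,11-dimethyldodec-1-en-3-one (fragment L), via Mannich base 13 (not isolated), via trimethylammonium iodide 14 (not isolated)
Conditions: LiN(iPr)2 (LDA), THF, −78 °C; CH2=NMe2+ I−, −78 °C → rt; MeI, Et2O, rt; aq. NaHCO3–CH2Cl2, rt
Reagents that add atoms: dimethyl(methylidene)ammonium iodide C=[N+](C)C.[I-]; iodomethane CI
Why: Kinetic deprotonation at the methyl group (C11), a Mannich reaction, quaternisation and E1cB elimination give the vinyl ketone, and the trisubstituted epoxides are inert to the cold lithium enolate.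

Step 10
Reactants: 10 fragment R; 15 fragment L
Product: 16 E-enone joining ring C through C13H2–C12H=C11H–C10(=O) to the diepoxide chain
Conditions: second-generation Hoveyda–Grubbs catalyst (5 mol %), 15 (2 equiv), CH2Cl2, 40 °C
Reagents that add atoms: none
Why: Olefin cross-metathesis between a readily homodimerising terminal alkene and an electron-poor vinyl ketone should be E-selective, and the tetrasubstituted alkene, the hindered 1,1-disubstituted alkene and the epoxides are spectators.

Step 11
Reactants: 16 the E-enone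
Product: 17 Z tert-butyldimethylsilyl enol ether at C10=C11
Conditions: tBuMe2SiH, RhCl(PPh3)3 (2 mol %), THF, 50 °C
Reagents that add atoms: tert-butyldimethylsilane CC(C)(C)[SiH](C)C
Why: Rhodium-catalysed 1,4-hydrosilylation of the s-cis bound enone places the enol double bond regiospecifically at C10=C11 with Z geometry, which enolisation of the saturated ketone could not do.

Step 12
Reactants: 17 the diepoxy Z enol silane
Product: 19 C10 ketone with trans-fused rings A and B (3S,6S,7S,11S; 3-OTBS), via bridged epoxonium triflate 18 (not isolated)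
Conditions: TBSOTf (1.1 equiv), 2,6-di-tert-butyl-4-methylpyridine (DTBMP, 2 equiv), CH2Cl2, −78 °C; Et3N, aq. NaHCO3
Reagents that add atoms: tert-butyldimethylsilyl triflate CC(C)(C)[Si](C)(C)OS(=O)(=O)C(F)(F)F
Why: TBSOTf silylates the terminal 2,3-epoxide, the oxygen of the 6,7-epoxide opens it at tertiary C2 to give the bridged epoxonium ion 18, and C11 of the enol silane then attacks tertiary C6 anti to the breaking C6–O bond, after which loss of the enol silyl group as TBSOTf unveils the C10 ketone. The closest known reaction type is the Lewis acid triggered endo-selective oxa/carbacyclisation of polyepoxides terminated by an enol silane. Ring A closes by endo opening of the 2,3-epoxide (O–C2 bond, an oxepane once C6–O is cut) and ring B by 6-endo opening of the epoxonium ion at C6 through a chair that holds both enol carbons in the new ring. C3 and C7 keep the C–O bonds set in step 8, C6 is inverted by the SN2-like attack so that O7 and C11 end anti (trans A/B fusion), and C11 is set by the Z enol geometry, which places C12 equatorial and is also the thermodynamic outcome next to the ketone. The step needs endo regiochemistry at both epoxides, C- rather than O-alkylation of the enol silane, and silence of the C14=C15 and isopropenyl alkenes: the first is secured by the cation-stabilising tertiary C2 and C6, the second by the six-membered chair against a strained enol ether alternative, and the third by distance (rings of nine or more atoms) and by DTBMP, which removes adventitious acid. Using the same silyl group in reagent and enol ether keeps the O3 protecting group uniform.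

Step 13
Reactants: 19 the C10 ketone
Product: 21 10R,22R-diol (3,18-bis-TBS ether), via 22-O-TES carbinol 20 (not isolated)
Conditions: MeLi, CeCl3, THF, −78 °C; aq. NH4Cl; crude, PPTS (cat.), MeOH–CH2Cl2, 0 °C
Reagents that add atoms: methyllithium [Li]C
Why: In this organocerium 1,2-addition the axial C6 methyl blocks axial approach, so methyl enters equatorially to give the axial 10R alcohol without enolising C11, and PPTS methanolysis then removes only the unhindered allylic TES group.

Step 14
Reactants: 21 the diol
Product: 23 22S allylic hydroperoxide (3,18-bis-TBS ether), via allylic mesylate 22 (not isolated)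
Conditions: Ms2O, Et3N, CH2Cl2, −40 °C; cold transfer into H2O2 (50 % aq., large excess), KOH, MeOH–THF, 0 °C
Reagents that add atoms: methanesulfonic anhydride CS(=O)(=O)OS(C)(=O)=O; hydrogen peroxide OO
Why: This is the classical alkyl hydroperoxide synthesis by sulfonate displacement, in which the alpha-effect nucleophile HOO− should invert 22R to 22S in an SN2 reaction, the chloride-free anhydride avoids an allylic chloride, the tertiary C10 alcohol is not sulfonylated, and the C18 silyl ether prevents tetrahydropyran formation.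

Step 15
Reactants: 23 the protected hydroperoxide
Product: 24 target CNP0271099.3
Conditions: HF·pyridine, pyridine, THF, 0 °C → rt
Reagents that add atoms: none
Why: Buffered fluoride desilylation of the two hindered TBS ethers runs under conditions that also liberate hydroperoxides from silyl peroxides, so the O–O bond, the tertiary alcohol and both alkenes should survive and no stereocenter is touched.

Compound list
1 | 2-methylcyclohexane-1,3-dione | CC1C(=O)CCCC1=O | starting material
2 | acrolein | C=CC=O | starting material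
3 | 3-(1-methyl-2,6-dioxocyclohexyl)propanal | CC1(CCC=O)C(=O)CCCC1=O | intermediate
4 | 2-bromopropene | C=C(C)Br | starting material
5 | 2-methyl-2-[(3R)-4-methyl-3-(triethylsilyloxy)pent-4-en-1-yl]cyclohexane-1,3-dione | C=C(C)[C@@H](CCC1(C)C(=O)CCCC1=O)O[Si](CC)(CC)CC | intermediate
6 | (2R,3R)-3-hydroxy-2-methyl-2-[(3R)-4-methyl-3-(triethylsilyloxy)pent-4-en-1-yl]cyclohexan-1-one | C=C(C)[C@@H](CC[C@@]1(C)C(=O)CCC[C@H]1O)O[Si](CC)(CC)CC | intermediate
7 | 18-O-TBS ether of 6 | C=C(C)[C@@H](CC[C@@]1(C)C(=O)CCC[C@H]1O[Si](C)(C)C(C)(C)C)O[Si](CC)(CC)CC | intermediate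
8 | C15-methyl ketone (2,6-dimethylcyclohexanone, C15 epimers) | C=C(C)[C@@H](CC[C@@]1(C)C(=O)C(C)CC[C@H]1O[Si](C)(C)C(C)(C)C)O[Si](CC)(CC)CC | intermediate
9 | C14 enol triflate with C14=C15 alkene (18R,19R,22R) | C=C(C)[C@@H](CC[C@@]1(C)C(OS(=O)(=O)C(F)(F)F)=C(C)CC[C@H]1O[Si](C)(C)C(C)(C)C)O[Si](CC)(CC)CC | intermediate
10 | fragment R, C14-allyl ring C diene (18R,19S,22R) | C=C(C)[C@@H](CC[C@@]1(C)C(CC=C)=C(C)CC[C@H]1O[Si](C)(C)C(C)(C)C)O[Si](CC)(CC)CC | intermediate
11 | (E)-geranylacetone, (5E)-6,10-dimethylundeca-5,9-dien-2-one | CC(C)=CCC/C(C)=C/CCC(C)=O | starting material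
12 | (5S,6S,9S)-5,6:9,10-diepoxy-6,10-dimethylundecan-2-one | CC1(C)O[C@H]1CC[C@]2(C)O[C@H]2CCC(C)=O | intermediate
13 | (6S,7S,10S)-1-(dimethylamino)-6,7:10,11-diepoxy-7,11-dimethyldodecan-3-one (Mannich base) | CC1(C)O[C@H]1CC[C@]2(C)O[C@H]2CCC(=O)CCN(C)C | intermediate
14 | trimethylammonium iodide of 13 | CC1(C)O[C@H]1CC[C@]2(C)O[C@H]2CCC(=O)CC[N+](C)(C)C.[I-] | intermediate
15 | fragment L, (6S,7S,10S)-6,7:10,11-diepoxy-7,11-dimethyldodec-1-en-3-one | CC1(C)O[C@H]1CC[C@]2(C)O[C@H]2CCC(=O)C=C | intermediate
16 | E-enone (C11=C12, C10 ketone; 3S,6S,7S,18R,19S,22R) | C=C(C)[C@@H](CC[C@@]1(C)C(C/C=C/C(=O)CC[C@@H]2O[C@@]2(C)CC[C@@H]3OC3(C)C)=C(C)CC[C@H]1O[Si](C)(C)C(C)(C)C)O[Si](CC)(CC)CC | intermediate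
17 | Z TBS enol ether at C10=C11 | C=C(C)[C@@H](CC[C@@]1(C)C(CC/C=C(\O[Si](C)(C)C(C)(C)C)CC[C@@H]2O[C@@]2(C)CC[C@@H]3OC3(C)C)=C(C)CC[C@H]1O[Si](C)(C)C(C)(C)C)O[Si](CC)(CC)CC | intermediate
18 | bridged epoxonium triflate (O bound to C2, C6 and C7; 3-OTBS) | C=C(C)[C@@H](CC[C@@]1(C)C(CC/C=C(\O[Si](C)(C)C(C)(C)C)CC[C@@H]2[O+]3[C@@]2(C)CC[C@H](O[Si](C)(C)C(C)(C)C)C3(C)C)=C(C)CC[C@H]1O[Si](C)(C)C(C)(C)C)O[Si](CC)(CC)CC.[O-]S(=O)(=O)C(F)(F)F | intermediate
19 | C10 ketone with trans-fused oxepane–cyclohexanone (3S,6S,7S,11S,18R,19S,22R) | C=C(C)[C@@H](CC[C@@]1(C)C(CC[C@H]2[C@]3(C)CC[C@H](O[Si](C)(C)C(C)(C)C)C(C)(C)O[C@H]3CCC2=O)=C(C)CC[C@H]1O[Si](C)(C)C(C)(C)C)O[Si](CC)(CC)CC | intermediate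
20 | 10R tertiary carbinol, 22-O-TES, 3,18-bis-O-TBS | C=C(C)[C@@H](CC[C@@]1(C)C(CC[C@H]2[C@]3(C)CC[C@H](O[Si](C)(C)C(C)(C)C)C(C)(C)O[C@H]3CC[C@@]2(C)O)=C(C)CC[C@H]1O[Si](C)(C)C(C)(C)C)O[Si](CC)(CC)CC | intermediate
21 | 10R,22R-diol, 3,18-bis-O-TBS | C=C(C)[C@@H](CC[C@@]1(C)C(CC[C@H]2[C@]3(C)CC[C@H](O[Si](C)(C)C(C)(C)C)C(C)(C)O[C@H]3CC[C@@]2(C)O)=C(C)CC[C@H]1O[Si](C)(C)C(C)(C)C)O | intermediate
22 | 22R allylic mesylate of 21 | C=C(C)[C@@H](CC[C@@]1(C)C(CC[C@H]2[C@]3(C)CC[C@H](O[Si](C)(C)C(C)(C)C)C(C)(C)O[C@H]3CC[C@@]2(C)O)=C(C)CC[C@H]1O[Si](C)(C)C(C)(C)C)OS(C)(=O)=O | intermediate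
23 | 22S allylic hydroperoxide, 3,18-bis-O-TBS | C=C(C)[C@H](CC[C@@]1(C)C(CC[C@H]2[C@]3(C)CC[C@H](O[Si](C)(C)C(C)(C)C)C(C)(C)O[C@H]3CC[C@@]2(C)O)=C(C)CC[C@H]1O[Si](C)(C)C(C)(C)C)OO | intermediate
24 | CNP0271099.3 (3S,6S,7S,10R,11S,18R,19S,22S) | C=C(C)[C@H](CC[C@@]1(C)C(CC[C@H]2[C@]3(C)CC[C@H](O)C(C)(C)O[C@H]3CC[C@@]2(C)O)=C(C)CC[C@H]1O)OO | target

Total step count: 15. Longest linear sequence: 13 (steps 1–7, then 10–15). Steps 8–9 form the short branch.

Steps most likely to fail

1. Step 12. In the large, flexible substrate three processes could divert the cascade. The internal epoxide may be silylated first, the enol silane may react through oxygen, or cationic intermediates may be lost to hydride shift or to the ring C alkenes.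

   The fallback runs the same ring closure on a truncated substrate and moves the fragment union behind it. It sets out from 15, later uses 9, and comes back at 20.
   - Compound 15 is cross-metathesised with allyl acetate (second-generation Hoveyda–Grubbs catalyst) to the E-enone acetate F1.
   - Conjugate hydrosilylation (tBuMe2SiH, RhCl(PPh3)3) gives the Z enol silane F2.
   - TBSOTf/DTBMP closes rings A and B to the bicyclic keto acetate F3.
   - Excess MeLi/CeCl3 adds to C10 from the equatorial side and removes the acetate, giving the primary/tertiary diol F4.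
   - I2, PPh3 and imidazole convert the primary alcohol into the iodide F5.
   - t-BuLi followed by B-methoxy-9-borabicyclo[3.3.1]nonane gives the alkyl borinate.
   - This borinate is joined to triflate 9 in a B-alkyl Suzuki–Miyaura coupling (Pd(dppf)Cl2, K3PO4, DMF–H2O). The coupling forms C13–C14 and delivers 20.

2. Step 14. The allylic mesylate may ionise with erosion of configuration at C22. It may also be attacked at the terminal methylene with allylic transposition, or eliminate to a diene in the protic basic medium.

   The fallback replaces free hydrogen peroxide by a monoprotected peroxide anion in a dipolar aprotic medium and merges unmasking with the last step. It sets out from 22 and comes back at 24.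
   - Compound 22 is treated with 2-methoxyprop-2-yl hydroperoxide (made by ozonolysis of 2,3-dimethylbut-2-ene in MeOH) and CsOH·H2O in DMF at 0 °C. This gives the 22S perketal F6, which can be purified and cannot form a dialkyl peroxide.
   - Aqueous HF in MeCN then cleaves the perketal and both TBS ethers to give 24.

3. Step 2. A ligand-free background addition may erode facial selectivity, and the chlorosilane may promote enolisation or aldol closure of the keto aldehyde.

   The fallback sets C22 by reduction instead of addition. It sets out from 3 and 4 and comes back at 6.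
   - Stoichiometric CrCl2 with catalytic NiCl2 in DMF gives the racemic allylic alcohol F7.
   - Dess–Martin periodinane gives the enone trione F8.
   - (S)-2-methyl-CBS-oxazaborolidine with catecholborane (2.2 equiv) reduces the enone carbonyl (alkenyl as the large group, giving 22R) and one ring carbonyl (18R, fixing C19). The product is the dihydroxy ketone F9.
   - TESCl (1 equiv) and imidazole at −20 °C silylate the unhindered allylic hydroxyl to give 6.

Further compounds
F1 | step 12 | (2E,8S,9S,12S-type) E-enone acetate, 4-oxo-7,8:11,12-diepoxy-8,12-dimethyltridec-2-en-1-yl acetate (3S,6S,7S) | CC1(C)O[C@H]1CC[C@]2(C)O[C@H]2CCC(=O)/C=C/COC(C)=O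
F2 | step 12 | Z TBS enol ether of the 11,12-dihydro ketone of F1 | CC1(C)O[C@H]1CC[C@]2(C)O[C@H]2CC/C(O[Si](C)(C)C(C)(C)C)=C/CCOC(C)=O
F3 | step 12 | bicyclic keto acetate (trans-fused rings A and B, 3-OTBS, C11 2-acetoxyethyl; 3S,6S,7S,11S) | CC(=O)OCC[C@H]1[C@]2(C)CC[C@H](O[Si](C)(C)C(C)(C)C)C(C)(C)O[C@H]2CCC1=O
F4 | step 12 | bicyclic diol (10R tertiary alcohol, C13 primary alcohol, 3-OTBS) | OCC[C@H]1[C@]2(C)CC[C@H](O[Si](C)(C)C(C)(C)C)C(C)(C)O[C@H]2CC[C@@]1(C)O
F5 | step 12 | C13 primary iodide of F4 | ICC[C@H]1[C@]2(C)CC[C@H](O[Si](C)(C)C(C)(C)C)C(C)(C)O[C@H]2CC[C@@]1(C)O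
F6 | step 14 | 22S 2-methoxyprop-2-yl perketal, 3,18-bis-O-TBS | C=C(C)[C@H](CC[C@@]1(C)C(CC[C@H]2[C@]3(C)CC[C@H](O[Si](C)(C)C(C)(C)C)C(C)(C)O[C@H]3CC[C@@]2(C)O)=C(C)CC[C@H]1O[Si](C)(C)C(C)(C)C)OOC(C)(C)OC
F7 | step 2 | racemic 2-(3-hydroxy-4-methylpent-4-en-1-yl)-2-methylcyclohexane-1,3-dione | C=C(C)C(O)CCC1(C)C(=O)CCCC1=O
F8 | step 2 | 2-methyl-2-(4-methyl-3-oxopent-4-en-1-yl)cyclohexane-1,3-dione | C=C(C)C(=O)CCC1(C)C(=O)CCCC1=O
F9 | step 2 | (2R,3R)-3-hydroxy-2-[(3R)-3-hydroxy-4-methylpent-4-en-1-yl]-2-methylcyclohexan-1-one | C=C(C)[C@@H](CC[C@@]1(C)C(=O)CCC[C@H]1O)O
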